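The synthesis rests on disconnecting the C1–C2 bond of the cyclohexenol ring A (clerodane numbering; ring A = C1–C5, C10). A tetracyclic 1,2-seco precursor already holding the cyclohexane ring B, the furan-fused cycloheptanone and the spiro γ-lactone carries a non-enolizable C2 enal on the lactone and an untouched C1 methylene. Because C1–H is vinylogously acidified by the C12 ketone through the furan C13=C16 bond, an intramolecular through-furan vinylogous aldol reaction closes ring A last and sets C1 and C2 in one operation. Ring B comes from an organocatalytic Michael–aldol cascade and two cuprate additions, the seven-membered ring from a Friedel–Crafts acylation.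

Key step: step 18

Remark: carbons are numbered as in clerodanes: ring B = C5–C10; lactone = C4, C5, C18, C19; cycloheptanone = C1, C9–C13, C16; furan = C13–C16; methyls C17 (on C8) and C20 (on C9).
Remark: compounds 23–32 are expected as E/Z mixtures at the C3=C4 alkylidene; the E isomer (C2 cis to C5), the one able to cyclize, is drawn.
Remark: 3-(furan-2-yl)propanal 6, ethyl bromoacetate 16 and (tert-butyldimethylsilyloxy)acetaldehyde 20 are taken as catalogue compounds.

Step 1
Reactants: 1 1-bromobutan-2-one; 2 ethyl glyoxylate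
Product: 5 ethyl (E)-4-oxohex-2-enoate, via phosphonium bromide 3 (not isolated), via keto ylide 4 (not isolated)
Conditions: PPh3, CH2Cl2, rt; then Et3N, 0 °C; then 2, rt
Reagents that add atoms: none
Why: Wittig olefination of the stabilized keto ylide, made in the flask from the phosphonium salt, with the aldehyde should give the E enoate.

Step 2
Reactants: 5 ethyl (E)-4-oxohex-2-enoate; 6 3-(furan-2-yl)propanal
Product: 8 ethyl (1R,2R)-2-(furan-2-ylmethyl)-4-methyl-5-oxocyclohex-3-ene-1-carboxylate, via Michael adduct 7 (not isolated)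
Conditions: (R)-2-[diphenyl(trimethylsilyloxy)methyl]pyrrolidine (10 mol %), PhCO2H (10 mol %), toluene, 0 °C → rt; then pyrrolidine (20 mol %), AcOH (20 mol %), 40 °C
Reagents that add atoms: none
Why: Enamine-catalysed Michael addition of the aldehyde to the carbon β to the ketone (diarylprolinol silyl ether catalysis) sets C10 by shielding of one enamine face and C5 by the syn topicity, and amine-catalysed intramolecular aldol condensation of the ethyl ketone methylene onto the aldehyde (Robinson-type annulation) then gives the 4,5-trans cyclohexenone.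

Step 3
Reactants: 8 ethyl (1R,2R)-2-(furan-2-ylmethyl)-4-methyl-5-oxocyclohex-3-ene-1-carboxylate
Product: 9 ethyl (1R,5R,6R)-6-(furan-2-ylmethyl)-4,5-dimethyl-3-(trimethylsilyloxy)cyclohex-3-ene-1-carboxylate
Conditions: Me2CuLi, Me3SiCl, THF, −78 °C
Reagents that add atoms: lithium dimethylcuprate [Li+].C[Cu-]C; chlorotrimethylsilane C[Si](C)(C)Cl
Why: Gilman cuprate 1,4-addition, accelerated by the silyl chloride and expected anti to the C10 furfuryl group, delivers the C9 methyl and traps the enolate as the silyl enol ether, the new C9 center being erased again in step 4.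

Step 4
Reactants: 9 ethyl (1R,5R,6R)-6-(furan-2-ylmethyl)-4,5-dimethyl-3-(trimethylsilyloxy)cyclohex-3-ene-1-carboxylate
Product: 10 ethyl (1R,2S)-2-(furan-2-ylmethyl)-3,4-dimethyl-5-oxocyclohex-3-ene-1-carboxylate
Conditions: Pd(OAc)2 (1.1 equiv), MeCN, rt
Reagents that add atoms: none
Why: Saegusa–Ito oxidation, in which the divalent palladium enolate formed from the silyl enol ether undergoes β-hydride elimination toward C9, should regenerate the enone now carrying the C9 methyl.

Step 5
Reactants: 10 ethyl (1R,2S)-2-(furan-2-ylmethyl)-3,4-dimethyl-5-oxocyclohex-3-ene-1-carboxylate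
Product: 12 ethyl (1R,2S,3R,4S)-3-ethenyl-2-(furan-2-ylmethyl)-3,4-dimethyl-5-oxocyclohexane-1-carboxylate, via silyl enol ether 11 (not isolated)
Conditions: CH2=CHMgBr, CuBr·SMe2 (20 mol %), Me3SiCl, HMPA, THF, −78 → −40 °C; then 1 M HCl, THF, 0 °C
Reagents that add atoms: vinylmagnesium bromide C=C[Mg]Br
Why: Copper-catalysed, silyl chloride-accelerated conjugate addition of the Grignard reagent should occur anti to the C10 furfuryl group, which A(1,2) strain with the C9 methyl holds pseudoaxial, creating quaternary C9 with methyl cis and vinyl trans to C1, and hydrolysis of the enol ether protonates C8 opposite the axial C9 methyl to leave the C8 methyl equatorial (also the thermodynamic position).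

Step 6
Reactants: 12 ethyl (1R,2S,3R,4S)-3-ethenyl-2-(furan-2-ylmethyl)-3,4-dimethyl-5-oxocyclohexane-1-carboxylate
Product: 13 ethyl (1R,2S,3R,4S,5R)-3-ethenyl-2-(furan-2-ylmethyl)-5-hydroxy-3,4-dimethylcyclohexane-1-carboxylate
Conditions: LiBH(s-Bu)3, THF, −78 °C; aq. NH4Cl
Reagents that add atoms: none
Why: The bulky trialkylborohydride should attack the ketone from the equatorial direction, the axial path being blocked by the axial C9 methyl, giving the axial C7 alcohol cis to the C8 methyl while the ester survives at −78 °C.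

Step 7
Reactants: 13 ethyl (1R,2S,3R,4S,5R)-3-ethenyl-2-(furan-2-ylmethyl)-5-hydroxy-3,4-dimethylcyclohexane-1-carboxylate
Product: 14 ethyl (1R,2S,3R,4S,5R)-5-(tert-butyldimethylsilyloxy)-3-ethenyl-2-(furan-2-ylmethyl)-3,4-dimethylcyclohexane-1-carboxylate
Conditions: t-BuMe2SiOTf, 2,6-lutidine, CH2Cl2, 0 °C
Reagents that add atoms: tert-butyldimethylsilyl triflate CC(C)(C)[Si](C)(C)OS(=O)(=O)C(F)(F)F
Why: Silylation with the silyl triflate is the standard way to protect a hindered axial secondary alcohol against the bases used later.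

Step 8
Reactants: 14 ethyl (1R,2S,3R,4S,5R)-5-(tert-butyldimethylsilyloxy)-3-ethenyl-2-(furan-2-ylmethyl)-3,4-dimethylcyclohexane-1-carboxylate
Product: 15 (1R,2S,3R,4S,5R)-5-(tert-butyldimethylsilyloxy)-3-ethenyl-2-(furan-2-ylmethyl)-3,4-dimethylcyclohexane-1-carbaldehyde
Conditions: i-Bu2AlH (1.1 equiv), CH2Cl2, −78 °C; aq. Rochelle salt
Reagents that add atoms: none
Why: Partial reduction of the ester with i-Bu2AlH at −78 °C stops at the tetrahedral aluminate, which releases the aldehyde on work-up.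

Step 9
Reactants: 15 (1R,2S,3R,4S,5R)-5-(tert-butyldimethylsilyloxy)-3-ethenyl-2-(furan-2-ylmethyl)-3,4-dimethylcyclohexane-1-carbaldehyde; 16 ethyl bromoacetate
Product: 17 ethyl 2-[(1R,2R,3R,4S,5R)-5-(tert-butyldimethylsilyloxy)-3-ethenyl-1-formyl-2-(furan-2-ylmethyl)-3,4-dimethylcyclohexyl]acetate
Conditions: KN(SiMe3)2, THF, −78 °C; then 16, −78 → −20 °C
Reagents that add atoms: none
Why: Alkylation of the potassium enolate of the α-branched aldehyde should take place from the equatorial side, because the axial face is blocked by the syn-axial C7 silyloxy and C9 methyl groups, so that quaternary C5 forms with the formyl group (C19) axial and the acetate arm (C4) equatorial.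

Step 10
Reactants: 17 ethyl 2-[(1R,2R,3R,4S,5R)-5-(tert-butyldimethylsilyloxy)-3-ethenyl-1-formyl-2-(furan-2-ylmethyl)-3,4-dimethylcyclohexyl]acetate
Product: 19 (5R,6R,7R,8S,9R)-9-(tert-butyldimethylsilyloxy)-7-ethenyl-6-(furan-2-ylmethyl)-7,8-dimethyl-2-oxaspiro[4.5]decan-3-one, via hydroxy ester 18 (not isolated)
Conditions: NaBH4, MeOH, 0 °C → rt; then PPTS (cat.), toluene, 60 °C
Reagents that add atoms: none
Why: Chemoselective borohydride reduction of the aldehyde gives a neopentyl alcohol that closes the spiro γ-lactone on the neighbouring ethyl ester (5-exo-trig lactonization).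

Step 11
Reactants: 19 (5R,6R,7R,8S,9R)-9-(tert-butyldimethylsilyloxy)-7-ethenyl-6-(furan-2-ylmethyl)-7,8-dimethyl-2-oxaspiro[4.5]decan-3-one; 20 (tert-butyldimethylsilyloxy)acetaldehyde
Product: 23 (4E,5S,6R,7R,8S,9R)-9-(tert-butyldimethylsilyloxy)-4-[2-(tert-butyldimethylsilyloxy)ethylidene]-7-ethenyl-6-(furan-2-ylmethyl)-7,8-dimethyl-2-oxaspiro[4.5]decan-3-one, via lithium aldolate 21 (not isolated), via aldol mesylate 22 (not isolated)
Conditions: LiN(i-Pr)2, THF, −78 °C; then 20; then MsCl, −78 → 0 °C; then DBU, rt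
Reagents that add atoms: none
Why: Aldol addition of the lactone lithium enolate, the only acidic site at this stage, followed by mesylation and E1cB elimination (aldol condensation) should give the α-alkylidene lactone, whose geometry need not be controlled because it is corrected in step 18.

Step 12
Reactants: 23 (4E,5S,6R,7R,8S,9R)-9-(tert-butyldimethylsilyloxy)-4-[2-(tert-butyldimethylsilyloxy)ethylidene]-7-ethenyl-6-(furan-2-ylmethyl)-7,8-dimethyl-2-oxaspiro[4.5]decan-3-one
Product: 25 (4E,5S,6R,7R,8S,9R)-9-(tert-butyldimethylsilyloxy)-4-[2-(tert-butyldimethylsilyloxy)ethylidene]-6-(furan-2-ylmethyl)-7-(2-hydroxyethyl)-7,8-dimethyl-2-oxaspiro[4.5]decan-3-one, via alkyl borane 24 (not isolated)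
Conditions: 9-BBN, THF, 0 °C → rt; then H2O2, aq. NaHCO3, 0 °C
Reagents that add atoms: hydrogen peroxide OO
Why: Anti-Markovnikov hydroboration–oxidation with 9-BBN should touch only the terminal vinyl group, the electron-poor trisubstituted alkylidene lactone, the lactone carbonyl and the furan being inert to this borane.

Step 13
Reactants: 25 (4E,5S,6R,7R,8S,9R)-9-(tert-butyldimethylsilyloxy)-4-[2-(tert-butyldimethylsilyloxy)ethylidene]-6-(furan-2-ylmethyl)-7-(2-hydroxyethyl)-7,8-dimethyl-2-oxaspiro[4.5]decan-3-one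
Product: 27 2-[(4E,5S,6R,7R,8S,9R)-9-(tert-butyldimethylsilyloxy)-4-[2-(tert-butyldimethylsilyloxy)ethylidene]-6-(furan-2-ylmethyl)-7,8-dimethyl-3-oxo-2-oxaspiro[4.5]decan-7-yl]acetic acid, via aldehyde 26 (not isolated)
Conditions: TEMPO (20 mol %), PhI(OAc)2 (2.5 equiv), MeCN/H2O (1:1), rt
Reagents that add atoms: water O
Why: Oxoammonium (TEMPO/PhI(OAc)2) oxidation in wet acetonitrile takes the primary alcohol through the aldehyde hydrate to the carboxylic acid under conditions that silyl ethers and furans tolerate.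

Step 14
Reactants: 27 2-[(4E,5S,6R,7R,8S,9R)-9-(tert-butyldimethylsilyloxy)-4-[2-(tert-butyldimethylsilyloxy)ethylidene]-6-(furan-2-ylmethyl)-7,8-dimethyl-3-oxo-2-oxaspiro[4.5]decan-7-yl]acetic acid
Product: 29 bis-silyl seco-ketone (5S,7R,8S,9R,10R), via acid chloride 28 (not isolated)
Conditions: 1-chloro-N,N,2-trimethylprop-1-en-1-amine, CH2Cl2, 0 °C; then SnCl4, CH2Cl2 (0.005 M), −78 → −20 °C
Reagents that add atoms: none
Why: Intramolecular Friedel–Crafts acylation of the 2-alkylfuran at C13, the only ring position the C11–C12 tether can reach, should close the cycloheptanone trans-fused to ring B, with the acid chloride made under neutral conditions and high dilution suppressing intermolecular attack at C15.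

Step 15
Reactants: 29 bis-silyl seco-ketone (5S,7R,8S,9R,10R)
Product: 30 seco-diol (5S,7R,8S,9R,10R)
Conditions: HF·pyridine, THF/pyridine, 0 °C → rt
Reagents that add atoms: none
Why: Fluoride-mediated desilylation should remove both the primary allylic and the hindered axial secondary silyl ether without affecting the lactone, ketone or furan.

Step 16
Reactants: 30 seco-diol (5S,7R,8S,9R,10R)
Product: 31 seco-hydroxy enal (5S,7R,8S,9R,10R)
Conditions: TEMPO (10 mol %), PhI(OAc)2 (1.1 equiv), CH2Cl2, rt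
Reagents that add atoms: none
Why: The oxoammonium oxidation is selective for the unhindered primary allylic alcohol over the axial C7 alcohol, which is flanked by two syn-axial groups.

Step 17
Reactants: 31 seco-hydroxy enal (5S,7R,8S,9R,10R)
Product: 32 seco-acetoxy enal (5S,7R,8S,9R,10R)
Conditions: Ac2O, Et3N, DMAP (cat.), CH2Cl2, rt
Reagents that add atoms: acetic anhydride CC(=O)OC(C)=O
Why: DMAP-catalysed acylation installs the C7 acetate on the only hydroxyl left, before the C2 hydroxyl exists.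

Step 18
Reactants: 32 seco-acetoxy enal (5S,7R,8S,9R,10R)
Product: 33 target CNP0182929.1 (1S,2S,5S,7R,8S,9R,10R)
Conditions: KOt-Bu (0.3 equiv), PhSH (0.1 equiv), t-BuOH/THF (1:10, 0.01 M), −20 → 0 °C; then AcOH
Reagents that add atoms: none
Why: Proposed new method: catalytic tert-butoxide reversibly enolizes the C12 ketone at C11 and, through the furan C13=C16 bond, at C1, and only the extended C1 dienolate can reach the C2 aldehyde, to which it adds in an intramolecular vinylogous aldol reaction with re-aromatization of the furan. The closest known reaction types are the lateral lithiation–aldol addition of 2-methyl-3-furoic acid derivatives and the base-mediated vinylogous aldol condensation of 2-methylchromones, whereas a ketone that also carries α'-hydrogens has not been used in this way. Ring A closes in a 6-(enolexo)-exo-trig mode. C1 is set by the chair-like transition state that extends the trans-fused ring B (H1 anti to H10, furan carbon C16 equatorial) and stays correctable because C1–H remains vinylogously acidic, while C2 is set by the pseudo-equatorial placement of the alkoxide trans to C16 under reversible aldol conditions. The step needs C1 over C11 selectivity, secured because C11 and the C4 side arm are 1,3-diequatorial on the locked ring B so that the C11 enolate cannot reach C2 and because the enal has no enolizable hydrogen, and it needs the E alkylidene geometry, secured by thiolate-mediated E/Z equilibration with only the E isomer able to cyclize.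

Compound list
1 | 1-bromobutan-2-one | CCC(=O)CBr | starting material
2 | ethyl glyoxylate | CCOC(=O)C=O | starting material
3 | (2-oxobutyl)triphenylphosphonium bromide | CCC(=O)C[P+](c1ccccc1)(c1ccccc1)c1ccccc1.[Br-] | intermediate (not isolated)
4 | 1-(triphenylphosphoranylidene)butan-2-one | CCC(=O)C=P(c1ccccc1)(c1ccccc1)c1ccccc1 | intermediate (not isolated)
5 | ethyl (E)-4-oxohex-2-enoate | CCC(=O)/C=C/C(=O)OCC | intermediate
6 | 3-(furan-2-yl)propanal | O=CCCc1ccco1 | starting material
7 | ethyl (2R)-2-[(2S)-1-(furan-2-yl)-3-oxopropan-2-yl]-4-oxohexanoate | CCC(=O)C[C@@H](C(=O)OCC)[C@H](Cc1ccco1)C=O | intermediate (not isolated)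
8 | ethyl (1R,2R)-2-(furan-2-ylmethyl)-4-methyl-5-oxocyclohex-3-ene-1-carboxylate | O=C1C[C@@H](C(=O)OCC)[C@H](Cc2ccco2)C=C1C | intermediate
9 | ethyl (1R,5R,6R)-6-(furan-2-ylmethyl)-4,5-dimethyl-3-(trimethylsilyloxy)cyclohex-3-ene-1-carboxylate | CC1=C(O[Si](C)(C)C)C[C@@H](C(=O)OCC)[C@H](Cc2ccco2)[C@H]1C | intermediate
10 | ethyl (1R,2S)-2-(furan-2-ylmethyl)-3,4-dimethyl-5-oxocyclohex-3-ene-1-carboxylate | O=C1C[C@@H](C(=O)OCC)[C@H](Cc2ccco2)C(C)=C1C | intermediate
11 | ethyl (1R,5R,6S)-5-ethenyl-6-(furan-2-ylmethyl)-4,5-dimethyl-3-(trimethylsilyloxy)cyclohex-3-ene-1-carboxylate | CC1=C(O[Si](C)(C)C)C[C@@H](C(=O)OCC)[C@H](Cc2ccco2)[C@@]1(C)C=C | intermediate (not isolated)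
12 | ethyl (1R,2S,3R,4S)-3-ethenyl-2-(furan-2-ylmethyl)-3,4-dimethyl-5-oxocyclohexane-1-carboxylate | O=C1C[C@@H](C(=O)OCC)[C@H](Cc2ccco2)[C@@](C)(C=C)[C@@H]1C | intermediate
13 | ethyl (1R,2S,3R,4S,5R)-3-ethenyl-2-(furan-2-ylmethyl)-5-hydroxy-3,4-dimethylcyclohexane-1-carboxylate | O[C@@H]1C[C@@H](C(=O)OCC)[C@H](Cc2ccco2)[C@@](C)(C=C)[C@@H]1C | intermediate
14 | ethyl (1R,2S,3R,4S,5R)-5-(tert-butyldimethylsilyloxy)-3-ethenyl-2-(furan-2-ylmethyl)-3,4-dimethylcyclohexane-1-carboxylate | CC(C)(C)[Si](C)(C)O[C@@H]1C[C@@H](C(=O)OCC)[C@H](Cc2ccco2)[C@@](C)(C=C)[C@@H]1C | intermediate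
15 | (1R,2S,3R,4S,5R)-5-(tert-butyldimethylsilyloxy)-3-ethenyl-2-(furan-2-ylmethyl)-3,4-dimethylcyclohexane-1-carbaldehyde | CC(C)(C)[Si](C)(C)O[C@@H]1C[C@@H](C=O)[C@H](Cc2ccco2)[C@@](C)(C=C)[C@@H]1C | intermediate
16 | ethyl bromoacetate | BrCC(=O)OCC | starting material
17 | ethyl 2-[(1R,2R,3R,4S,5R)-5-(tert-butyldimethylsilyloxy)-3-ethenyl-1-formyl-2-(furan-2-ylmethyl)-3,4-dimethylcyclohexyl]acetate | CC(C)(C)[Si](C)(C)O[C@@H]1C[C@@](C=O)(CC(=O)OCC)[C@H](Cc2ccco2)[C@@](C)(C=C)[C@@H]1C | intermediate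
18 | ethyl 2-[(1R,2R,3R,4S,5R)-5-(tert-butyldimethylsilyloxy)-3-ethenyl-2-(furan-2-ylmethyl)-1-(hydroxymethyl)-3,4-dimethylcyclohexyl]acetate | CC(C)(C)[Si](C)(C)O[C@@H]1C[C@@](CO)(CC(=O)OCC)[C@H](Cc2ccco2)[C@@](C)(C=C)[C@@H]1C | intermediate (not isolated)
19 | (5R,6R,7R,8S,9R)-9-(tert-butyldimethylsilyloxy)-7-ethenyl-6-(furan-2-ylmethyl)-7,8-dimethyl-2-oxaspiro[4.5]decan-3-one | CC(C)(C)[Si](C)(C)O[C@@H]1C[C@]2(COC(=O)C2)[C@H](Cc3ccco3)[C@@](C)(C=C)[C@@H]1C | intermediate
20 | (tert-butyldimethylsilyloxy)acetaldehyde | CC(C)(C)[Si](C)(C)OCC=O | starting material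
21 | lithium aldolate of 19 and 20 (alkoxide at C3; mixture at C3 and C4) | CC(C)(C)[Si](C)(C)O[C@@H]1C[C@]2(COC(=O)C2C([O-])CO[Si](C)(C)C(C)(C)C)[C@H](Cc3ccco3)[C@@](C)(C=C)[C@@H]1C.[Li+] | intermediate (not isolated)
22 | C3 mesylate of the aldol adduct (mixture at C3 and C4) | CC(C)(C)[Si](C)(C)O[C@@H]1C[C@]2(COC(=O)C2C(CO[Si](C)(C)C(C)(C)C)OS(C)(=O)=O)[C@H](Cc3ccco3)[C@@](C)(C=C)[C@@H]1C | intermediate (not isolated)
23 | (4E,5S,6R,7R,8S,9R)-9-(tert-butyldimethylsilyloxy)-4-[2-(tert-butyldimethylsilyloxy)ethylidene]-7-ethenyl-6-(furan-2-ylmethyl)-7,8-dimethyl-2-oxaspiro[4.5]decan-3-one | CC(C)(C)[Si](C)(C)O[C@@H]1C[C@]2(COC(=O)/C2=C/CO[Si](C)(C)C(C)(C)C)[C@H](Cc3ccco3)[C@@](C)(C=C)[C@@H]1C | intermediate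
24 | B-alkyl-9-borabicyclo[3.3.1]nonane from 23 (boron on C12) | CC(C)(C)[Si](C)(C)O[C@@H]1C[C@]2(COC(=O)/C2=C/CO[Si](C)(C)C(C)(C)C)[C@H](Cc3ccco3)[C@@](C)(CCB3C4CCCC3CCC4)[C@@H]1C | intermediate (not isolated)
25 | (4E,5S,6R,7R,8S,9R)-9-(tert-butyldimethylsilyloxy)-4-[2-(tert-butyldimethylsilyloxy)ethylidene]-6-(furan-2-ylmethyl)-7-(2-hydroxyethyl)-7,8-dimethyl-2-oxaspiro[4.5]decan-3-one | CC(C)(C)[Si](C)(C)O[C@@H]1C[C@]2(COC(=O)/C2=C/CO[Si](C)(C)C(C)(C)C)[C@H](Cc3ccco3)[C@@](C)(CCO)[C@@H]1C | intermediate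
26 | 2-[(4E,5S,6R,7R,8S,9R)-9-(tert-butyldimethylsilyloxy)-4-[2-(tert-butyldimethylsilyloxy)ethylidene]-6-(furan-2-ylmethyl)-7,8-dimethyl-3-oxo-2-oxaspiro[4.5]decan-7-yl]acetaldehyde | CC(C)(C)[Si](C)(C)O[C@@H]1C[C@]2(COC(=O)/C2=C/CO[Si](C)(C)C(C)(C)C)[C@H](Cc3ccco3)[C@@](C)(CC=O)[C@@H]1C | intermediate (not isolated)
27 | 2-[(4E,5S,6R,7R,8S,9R)-9-(tert-butyldimethylsilyloxy)-4-[2-(tert-butyldimethylsilyloxy)ethylidene]-6-(furan-2-ylmethyl)-7,8-dimethyl-3-oxo-2-oxaspiro[4.5]decan-7-yl]acetic acid | CC(C)(C)[Si](C)(C)O[C@@H]1C[C@]2(COC(=O)/C2=C/CO[Si](C)(C)C(C)(C)C)[C@H](Cc3ccco3)[C@@](C)(CC(=O)O)[C@@H]1C | intermediate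
28 | acid chloride of 27 | CC(C)(C)[Si](C)(C)O[C@@H]1C[C@]2(COC(=O)/C2=C/CO[Si](C)(C)C(C)(C)C)[C@H](Cc3ccco3)[C@@](C)(CC(=O)Cl)[C@@H]1C | intermediate (not isolated)
29 | bis-silyl seco-ketone (5S,7R,8S,9R,10R): ring B trans-fused to the furan-fused cycloheptanone (C12 ketone), C5 spiro γ-lactone with (E)-2-(tert-butyldimethylsilyloxy)ethylidene at C4, axial C7 silyl ether | CC(C)(C)[Si](C)(C)O[C@@H]1C[C@]2(COC(=O)/C2=C/CO[Si](C)(C)C(C)(C)C)[C@@H]3Cc4occc4C(=O)C[C@@]3(C)[C@@H]1C | intermediate
30 | seco-diol (5S,7R,8S,9R,10R): as 29 with free C7 hydroxyl and free primary allylic C2 hydroxyl | O[C@@H]1C[C@]2(COC(=O)/C2=C/CO)[C@@H]3Cc4occc4C(=O)C[C@@]3(C)[C@@H]1C | intermediate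
31 | seco-hydroxy enal (5S,7R,8S,9R,10R): as 30 with the C2 aldehyde | O[C@@H]1C[C@]2(COC(=O)/C2=C/C=O)[C@@H]3Cc4occc4C(=O)C[C@@]3(C)[C@@H]1C | intermediate
32 | seco-acetoxy enal (5S,7R,8S,9R,10R): as 31 with the C7 acetate | CC(=O)O[C@@H]1C[C@]2(COC(=O)/C2=C/C=O)[C@@H]3Cc4occc4C(=O)C[C@@]3(C)[C@@H]1C | intermediate
33 | target CNP0182929.1: (1S,2S,5S,7R,8S,9R,10R)-7-acetoxy-2-hydroxy-12-oxo-15,16-epoxy-1,16-cyclocleroda-3,13(16),14-trien-18,19-olide | CC(=O)O[C@@H]1C[C@@]23COC(=O)C2=C[C@H](O)[C@H]2c4occc4C(=O)C[C@@](C)([C@@H]1C)[C@@H]23 | target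

Total step count: 18. Longest linear sequence: 18 steps (1 and 2 to 33).

Steps most likely to fail

Step 18. Enolization may stay at C11, so that ring closure never starts, or renewed deprotonation at C1 may expel the C2 hydroxyl after cyclization; the alkoxide may also attack the enal or the acetate faster than it enolizes the ketone. The fallback generates the same C1 nucleophile regiospecifically from a halide by known reactions. It sets out from 30: both hydroxyls are acetylated (Ac2O, DMAP, pyridine) to give the diacetate F1. Wohl–Ziegler bromination (NBS, AIBN, PhCF3, 80 °C) at the furfuryl position C1, activated by the 3-acyl furan while the acetoxy-bearing allylic position is deactivated, gives the C1 bromide F2. Lipase-catalysed hydrolysis (Candida antarctica lipase B, pH 7 buffer/acetone) of the primary allylic acetate alone gives the bromo alcohol F3, and MnO2 in CH2Cl2 gives the bromo enal F4. CrCl2 in THF/DMF then turns the bromide into the organochromium reagent (Nozaki–Hiyama-type, vinylogous Reformatsky addition), which adds to the C2 aldehyde and closes ring A, coming back to the route at 33.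

Step 5. Conjugate addition to the tetrasubstituted β-carbon, flanked by the C10 side chain, may be outrun by 1,2-addition or enolization, and facial selectivity may erode. The fallback sets out from 10: nickel-catalysed conjugate addition of the alkynylalane Me3SiC≡CAlMe2 (Ni(acac)2, i-Bu2AlH, Et2O, −5 °C), a small linear nucleophile, gives the silylalkynyl ketone F5. Desilylation (Bu4NF, AcOH, THF) gives the ethynyl ketone F6, and semi-hydrogenation (H2, Pd/CaCO3 poisoned with Pb(OAc)2, quinoline, EtOAc) comes back to the route at 12.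

Step 14. Intermolecular acylation at the free furan α-position C15, or Lewis acid-induced decomposition of the furan and the allylic silyl ether, may outrun the seven-membered ring closure. The fallback sets out from 27: amide coupling (Me2NH·HCl, EDC·HCl, HOBt, i-Pr2NEt, CH2Cl2) gives the dimethylamide F7. Electrophilic amide activation (Tf2O, 2-chloropyridine, CH2Cl2, −78 → 0 °C) triggers an intramolecular Vilsmeier–Haack-type cyclization at C13 to the cyclic iminium triflate F8, and aqueous NaHCO3 hydrolysis comes back to the route at 29.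

Further compounds
F1 | step 18 | seco-diacetate (C7 acetate and C2 primary allylic acetate) | CC(=O)O[C@@H]1C[C@]2(COC(=O)/C2=C/COC(C)=O)[C@@H]3Cc4occc4C(=O)C[C@@]3(C)[C@@H]1C
F2 | step 18 | C1 bromide of the seco-diacetate (C1 epimers) | CC(=O)O[C@@H]1C[C@]2(COC(=O)/C2=C/COC(C)=O)[C@@H]3C(Br)c4occc4C(=O)C[C@@]3(C)[C@@H]1C
F3 | step 18 | C1 bromo C2 alcohol with C7 acetate | CC(=O)O[C@@H]1C[C@]2(COC(=O)/C2=C/CO)[C@@H]3C(Br)c4occc4C(=O)C[C@@]3(C)[C@@H]1C
F4 | step 18 | C1 bromo seco-acetoxy enal | CC(=O)O[C@@H]1C[C@]2(COC(=O)/C2=C/C=O)[C@@H]3C(Br)c4occc4C(=O)C[C@@]3(C)[C@@H]1C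
F5 | step 5 | ethyl (1R,2S,3R,4S)-2-(furan-2-ylmethyl)-3,4-dimethyl-5-oxo-3-[(trimethylsilyl)ethynyl]cyclohexane-1-carboxylate | O=C1C[C@@H](C(=O)OCC)[C@H](Cc2ccco2)[C@@](C)(C#C[Si](C)(C)C)[C@@H]1C
F6 | step 5 | ethyl (1R,2S,3R,4S)-3-ethynyl-2-(furan-2-ylmethyl)-3,4-dimethyl-5-oxocyclohexane-1-carboxylate | O=C1C[C@@H](C(=O)OCC)[C@H](Cc2ccco2)[C@@](C)(C#C)[C@@H]1C
F7 | step 14 | N,N-dimethylamide of acid 27 | CC(C)(C)[Si](C)(C)O[C@@H]1C[C@]2(COC(=O)/C2=C/CO[Si](C)(C)C(C)(C)C)[C@H](Cc3ccco3)[C@@](C)(CC(=O)N(C)C)[C@@H]1C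
F8 | step 14 | cyclic C12 N,N-dimethyliminium triflate of 29 | CC(C)(C)[Si](C)(C)O[C@@H]1C[C@]2(COC(=O)/C2=C/CO[Si](C)(C)C(C)(C)C)[C@@H]3Cc4occc4C(=[N+](C)C)C[C@@]3(C)[C@@H]1C.[O-]S(=O)(=O)C(F)(F)F
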